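Everything rests on cutting ring C of the 5,7-dihydroxychromanone at O1–C8a and C4–C4a. In ring A the ether oxygen O1 (on C8a) and the C4 carbonyl (on C4a) are neighbours, and C4a is flanked on its other side by the oxygenated C5; a 3-alkoxybenzyne that takes up an alkoxide at its remote carbon and an acyl group at the carbon beside the alkoxy group gives precisely this array. One operation therefore unmasks 3,5-bis(benzyloxy)benzyne and the alkoxide of a (3S)-3-silyloxy ester and closes ring C with the C2–O bond untouched. The precursor is the benzyl-protected rings D–E–F flavanone bearing, on ring B, a methyl (3S)-3-(trimethylsilyloxy)propanoate chain.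

Key step: step 12

Assumption: rotamers about the C3'–C8'' biaryl bond are taken to interconvert at room temperature and are treated as one compound; the antipode named for each chiral ligand is the one expected from the accepted model for simple substrates, and its mirror image is used if a trial run shows the opposite sense.

Shorthand used in names: Ar* = 4-(benzyloxy)-3-[(2S)-5-(benzyloxy)-2-[4-(benzyloxy)phenyl]-7-methoxy-4-oxochroman-8-yl]phenyl.

Step 1
Reactants: 1 1-(2,6-dihydroxy-4-methoxyphenyl)ethan-1-one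
Product: 2 1-[2-(benzyloxy)-6-hydroxy-4-methoxyphenyl]ethan-1-one
Conditions: BnBr (1.05 equiv), K2CO3, acetone, reflux
Reagents that add atoms: benzyl bromide, BrCc1ccccc1
Why: Williamson ether synthesis; after the first benzylation the remaining hydroxyl is locked in a hydrogen bond to the acetyl carbonyl and should resist a second alkylation.

Step 2
Reactants: 2 1-[2-(benzyloxy)-6-hydroxy-4-methoxyphenyl]ethan-1-one
Product: 3 1-[6-(benzyloxy)-2-hydroxy-3-iodo-4-methoxyphenyl]ethan-1-one
Conditions: BnMe3N·ICl2 (1.05 equiv), NaHCO3, CH2Cl2/MeOH, rt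
Reagents that add atoms: benzyltrimethylammonium dichloroiodate, C[N+](C)(C)Cc1ccccc1.Cl[I-]Cl
Why: Electrophilic aromatic iodination; 2-hydroxy-4,6-dialkoxyacetophenones are known to be iodinated at the carbon between the chelated phenol and the 4-alkoxy group, the other free position being crowded by two ethers.

Step 3
Reactants: 3 1-[6-(benzyloxy)-2-hydroxy-3-iodo-4-methoxyphenyl]ethan-1-one
Product: 5 5-(benzyloxy)-8-iodo-7-methoxy-4H-chromen-4-one, via enaminone 4 (not isolated)
Conditions: Me2NCH(OMe)2, toluene, 95 °C; then conc. HCl, CH2Cl2, 40 °C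
Reagents that add atoms: N,N-dimethylformamide dimethyl acetal, COC(OC)N(C)C
Why: Enaminone formation at the acetyl methyl group followed by acid-promoted cyclisation of the phenol with loss of dimethylamine (standard chromone synthesis); the iodine sits next to the phenol that becomes O1'' and therefore ends on C8''.

Step 4
Reactants: 6 3-bromo-4-hydroxybenzaldehyde
Product: 7 4-(benzyloxy)-3-bromobenzaldehyde
Conditions: BnBr, K2CO3, DMF, rt
Reagents that add atoms: benzyl bromide, BrCc1ccccc1
Why: Williamson ether synthesis on an acidic para-formylphenol, which should be clean at room temperature.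

Step 5
Reactants: 7 4-(benzyloxy)-3-bromobenzaldehyde
Product: 8 4-(benzyloxy)-3-(4,4,5,5-tetramethyl-1,3,2-dioxaborolan-2-yl)benzaldehyde
Conditions: B2pin2, PdCl2(dppf) (3 mol %), KOAc, 1,4-dioxane, 90 °C
Reagents that add atoms: bis(pinacolato)diboron, CC1(C)OB(OC1(C)C)B1OC(C)(C)C(C)(C)O1
Why: Miyaura borylation; the weak acetate base tolerates the aldehyde and does not promote homocoupling.

Step 6
Reactants: 5 5-(benzyloxy)-8-iodo-7-methoxy-4H-chromen-4-one; 8 4-(benzyloxy)-3-(4,4,5,5-tetramethyl-1,3,2-dioxaborolan-2-yl)benzaldehyde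
Product: 9 4-(benzyloxy)-3-[5-(benzyloxy)-7-methoxy-4-oxo-4H-chromen-8-yl]benzaldehyde
Conditions: Pd(OAc)2 (5 mol %), SPhos (10 mol %), K3PO4, toluene/H2O (10:1), 70 °C
Reagents that add atoms: none
Why: Suzuki–Miyaura coupling; the dialkylbiarylphosphine is suited to biaryls with three ortho substituents, and the aryl iodide should couple at a temperature that spares the chromone from the base.

Step 7
Reactants: 9 4-(benzyloxy)-3-[5-(benzyloxy)-7-methoxy-4-oxo-4H-chromen-8-yl]benzaldehyde; 10 [4-(benzyloxy)phenyl]boronic acid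
Product: 11 4-(benzyloxy)-3-{(2S)-5-(benzyloxy)-2-[4-(benzyloxy)phenyl]-7-methoxy-4-oxochroman-8-yl}benzaldehyde
Conditions: 10 (3 equiv), [Rh(OH)(C8H12)]2 (2.5 mol %; C8H12 = 1,5-cyclooctadiene), (S)-2,2'-bis[bis(3,4,5-trifluorophenyl)phosphino]-6,6'-dimethoxy-1,1'-biphenyl (5.5 mol %), toluene/H2O (10:1), 50 °C
Reagents that add atoms: none
Why: Rhodium-catalysed asymmetric 1,4-addition of an arylboronic acid to a chromone (Hayashi–Miyaura reaction), in which the chiral bisphosphine selects the face of C2'' for aryl insertion and so sets the (2''S) centre; the electron-poor ligand should make the addition fast in a nearly neutral two-phase medium so that the flavanone does not ring-open, and the para-alkoxybenzaldehyde is a poor acceptor for aryl–rhodium 1,2-addition.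

Step 8
Reactants: 11 4-(benzyloxy)-3-{(2S)-5-(benzyloxy)-2-[4-(benzyloxy)phenyl]-7-methoxy-4-oxochroman-8-yl}benzaldehyde
Product: 13 methyl (3S)-3-Ar*-3-hydroxypropanoate, via trichlorosilyl ether 12 (not isolated)
Conditions: CH2=C(OMe)OSiMe2t-Bu (1.3 equiv), SiCl4 (1.5 equiv), N,N'-bis[(11bS)-3,5-dimethyl-4-oxido-3,5-dihydro-4H-dinaphtho[2,1-d:1',2'-f][1,3,2]diazaphosphepin-4-yl]-N,N'-dimethylpentane-1,5-diamine (5 mol %), i-Pr2NEt (10 mol %), CH2Cl2, −78 °C; then sat. aq. NaHCO3
Reagents that add atoms: 1-(tert-butyldimethylsilyloxy)-1-methoxyethene, C=C(OC)O[Si](C)(C)C(C)(C)C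
Why: Lewis-base-catalysed, SiCl4-mediated Mukaiyama acetate aldol addition, in which the chiral phosphoramide-bound silicon cation activates the aldehyde and exposes its Si face to the ketene acetal to set the (3S) carbinol while the much less electrophilic chromanone carbonyl is left alone; chromatography of 13 should also remove the diastereomers that stem from the minor enantiomers of steps 7 and 8.

Step 9
Reactants: 13 methyl (3S)-3-Ar*-3-hydroxypropanoate
Product: 14 methyl (3S)-3-Ar*-3-[(trimethylsilyl)oxy]propanoate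
Conditions: Me3SiCl (1.5 equiv), imidazole (3 equiv), CH2Cl2, 0 °C; cold aq. NaHCO3 wash, filtration through Et3N-deactivated silica, used at once
Reagents that add atoms: chlorotrimethylsilane, C[Si](C)(C)Cl
Why: Silylation of a secondary alcohol with a silyl chloride and imidazole, under conditions too mild to disturb either stereocentre.

Step 10
Reactants: 15 3,5-bis(benzyloxy)phenol
Product: 16 3,5-bis(benzyloxy)-2-bromophenol
Conditions: NBS (1.0 equiv), i-Pr2NH (10 mol %), CH2Cl2, −78 °C
Reagents that add atoms: N-bromosuccinimide, O=C1CCC(=O)N1Br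
Why: Electrophilic aromatic bromination with amine-mediated ortho delivery; the two positions ortho to the hydroxyl are equivalent, and any 4-bromo isomer is removed by chromatography.

Step 11
Reactants: 16 3,5-bis(benzyloxy)-2-bromophenol
Product: 19 3,5-bis(benzyloxy)-2-(trimethylsilyl)phenyl trifluoromethanesulfonate, via aryl silyl ether 17 (not isolated), via lithium silylphenoxide 18 (not isolated)
Conditions: (Me3Si)2NH, THF, 70 °C, then evaporation; n-BuLi, THF, −78 °C; Tf2O, −78 °C
Reagents that add atoms: hexamethyldisilazane, C[Si](C)(C)N[Si](C)(C)C; trifluoromethanesulfonic anhydride, O=S(=O)(OS(=O)(=O)C(F)(F)F)C(F)(F)F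
Why: O-silylation, bromine–lithium exchange with retro-Brook migration of silicon from oxygen to carbon, and triflation of the resulting phenoxide (the standard route to ortho-silylaryl triflates); the exchange at −78 °C should be faster than benzylic deprotonation of the ethers.

Step 12
Reactants: 14 methyl (3S)-3-Ar*-3-[(trimethylsilyl)oxy]propanoate; 19 3,5-bis(benzyloxy)-2-(trimethylsilyl)phenyl trifluoromethanesulfonate
Product: 23 (2S)-5,7-bis(benzyloxy)-2-{4-(benzyloxy)-3-[(2S)-5-(benzyloxy)-2-[4-(benzyloxy)phenyl]-7-methoxy-4-oxochroman-8-yl]phenyl}chroman-4-one, via aryne 20 (not isolated), via potassium alkoxide 21 (not isolated), via aryl anion 22 (not isolated)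
Conditions: 19 (1.5 equiv), KF (3 equiv), 18-crown-6 (3 equiv), THF, 0 °C → rt; pH 7 buffer quench at 0 °C
Reagents that add atoms: none
Why: Proposed new method: fluoride removes the carbon-bound silyl group of 19 with loss of triflate to give aryne 20 and frees alkoxide 21 from the O-silyl group of 14 in an aprotic medium; 21 should add to the aryne carbon remote from the flanking benzyloxy group (the future C8a), and the aryl anion 22 thus placed on C4a should attack the methyl ester, expel methoxide and form the C4–C4a bond. The closest known reactions are the fluoride-triggered annulation of arynes with salicylate esters to xanthones and the insertion of arynes into O–H bonds and into bonds of carboxylic acid derivatives; an aliphatic β-silyloxy ester has not been used in this way. Ring C closes by a 6-exo-trig acyl substitution. No stereocentre is created, and since the bond from C2 to oxygen is not cleaved at any point the (S) configuration from step 8 should pass through unchanged. The regioselectivity needed is secured by the benzyloxy group on the aryne carbon C3, whose inductive pull and the ring distortion it causes steer nucleophiles to C1 and leave the anion beside that oxygen, while acyl capture is favoured over protonation because the silyl ether carries no O–H and THF offers no acidic C–H. The expelled methoxide should be silylated by Me3SiF or by unreacted 14 to Me3SiOMe, so the medium stays close to neutral and both C2 centres are shielded from E1cB ring opening.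

Step 13
Reactants: 23 (2S)-5,7-bis(benzyloxy)-2-{4-(benzyloxy)-3-[(2S)-5-(benzyloxy)-2-[4-(benzyloxy)phenyl]-7-methoxy-4-oxochroman-8-yl]phenyl}chroman-4-one
Product: 24 (2S)-5,7-dihydroxy-2-{4-hydroxy-3-[(2S)-5-hydroxy-2-(4-hydroxyphenyl)-7-methoxy-4-oxochroman-8-yl]phenyl}chroman-4-one
Conditions: H2 (1 atm), 10% Pd/C, EtOAc/MeOH, rt
Reagents that add atoms: none
Why: Catalytic hydrogenolysis of five aryl benzyl ethers under neutral conditions, which should leave the methyl ether, both ketones and both flavanone stereocentres untouched if stopped at full debenzylation.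

Compound list

1 | 1-(2,6-dihydroxy-4-methoxyphenyl)ethan-1-one | CC(=O)c1c(O)cc(OC)cc1O | starting material
2 | 1-[2-(benzyloxy)-6-hydroxy-4-methoxyphenyl]ethan-1-one | CC(=O)c1c(O)cc(OC)cc1OCc1ccccc1 | intermediate
3 | 1-[6-(benzyloxy)-2-hydroxy-3-iodo-4-methoxyphenyl]ethan-1-one | CC(=O)c1c(O)c(I)c(OC)cc1OCc1ccccc1 | intermediate
4 | (2E)-1-[6-(benzyloxy)-2-hydroxy-3-iodo-4-methoxyphenyl]-3-(dimethylamino)prop-2-en-1-one | CN(C)/C=C/C(=O)c1c(O)c(I)c(OC)cc1OCc1ccccc1 | intermediate (not isolated)
5 | 5-(benzyloxy)-8-iodo-7-methoxy-4H-chromen-4-one | COc1cc(OCc2ccccc2)c2c(c1I)occc2=O | intermediate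
6 | 3-bromo-4-hydroxybenzaldehyde | O=Cc1ccc(O)c(Br)c1 | starting material
7 | 4-(benzyloxy)-3-bromobenzaldehyde | O=Cc1ccc(OCc2ccccc2)c(Br)c1 | intermediate
8 | 4-(benzyloxy)-3-(4,4,5,5-tetramethyl-1,3,2-dioxaborolan-2-yl)benzaldehyde | O=Cc1ccc(OCc2ccccc2)c(c1)B1OC(C)(C)C(C)(C)O1 | intermediate
9 | 4-(benzyloxy)-3-[5-(benzyloxy)-7-methoxy-4-oxo-4H-chromen-8-yl]benzaldehyde | COc1cc(OCc2ccccc2)c2c(c1-c1cc(C=O)ccc1OCc1ccccc1)occc2=O | intermediate
10 | [4-(benzyloxy)phenyl]boronic acid | OB(O)c1ccc(OCc2ccccc2)cc1 | starting material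
11 | 4-(benzyloxy)-3-{(2S)-5-(benzyloxy)-2-[4-(benzyloxy)phenyl]-7-methoxy-4-oxochroman-8-yl}benzaldehyde | COc1cc(OCc2ccccc2)c2c(c1-c1cc(C=O)ccc1OCc1ccccc1)O[C@H](c1ccc(OCc3ccccc3)cc1)CC2=O | intermediate
12 | methyl (3S)-3-Ar*-3-[(trichlorosilyl)oxy]propanoate | COc1cc(OCc2ccccc2)c2c(c1-c1cc([C@@H](O[Si](Cl)(Cl)Cl)CC(=O)OC)ccc1OCc1ccccc1)O[C@H](c1ccc(OCc3ccccc3)cc1)CC2=O | intermediate (not isolated)
13 | methyl (3S)-3-Ar*-3-hydroxypropanoate | COc1cc(OCc2ccccc2)c2c(c1-c1cc([C@@H](O)CC(=O)OC)ccc1OCc1ccccc1)O[C@H](c1ccc(OCc3ccccc3)cc1)CC2=O | intermediate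
14 | methyl (3S)-3-Ar*-3-[(trimethylsilyl)oxy]propanoate | COc1cc(OCc2ccccc2)c2c(c1-c1cc([C@@H](O[Si](C)(C)C)CC(=O)OC)ccc1OCc1ccccc1)O[C@H](c1ccc(OCc3ccccc3)cc1)CC2=O | intermediate (precursor of the key step)
15 | 3,5-bis(benzyloxy)phenol | Oc1cc(OCc2ccccc2)cc(OCc2ccccc2)c1 | starting material
16 | 3,5-bis(benzyloxy)-2-bromophenol | Oc1cc(OCc2ccccc2)cc(OCc2ccccc2)c1Br | intermediate
17 | [3,5-bis(benzyloxy)-2-bromophenoxy]trimethylsilane | C[Si](C)(C)Oc1cc(OCc2ccccc2)cc(OCc2ccccc2)c1Br | intermediate (not isolated)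
18 | lithium 3,5-bis(benzyloxy)-2-(trimethylsilyl)phenolate | [Li+].[O-]c1cc(OCc2ccccc2)cc(OCc2ccccc2)c1[Si](C)(C)C | intermediate (not isolated)
19 | 3,5-bis(benzyloxy)-2-(trimethylsilyl)phenyl trifluoromethanesulfonate | C[Si](C)(C)c1c(OCc2ccccc2)cc(OCc2ccccc2)cc1OS(=O)(=O)C(F)(F)F | intermediate (aryne precursor)
20 | 3,5-bis(benzyloxy)benzyne (1,2-didehydro-3,5-bis(benzyloxy)benzene) | O(Cc1ccccc1)C1=CC(OCc2ccccc2)=CC#C1 | intermediate (not isolated)
21 | potassium (1S)-1-Ar*-3-methoxy-3-oxopropan-1-olate | COc1cc(OCc2ccccc2)c2c(c1-c1cc([C@@H]([O-])CC(=O)OC)ccc1OCc1ccccc1)O[C@H](c1ccc(OCc3ccccc3)cc1)CC2=O.[K+] | intermediate (not isolated)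
22 | potassium 4,6-bis(benzyloxy)-2-{[(1S)-1-Ar*-3-methoxy-3-oxopropyl]oxy}benzen-1-ide | COc1cc(OCc2ccccc2)c2c(c1-c1cc([C@@H](Oc3cc(OCc4ccccc4)cc(OCc4ccccc4)[c-]3)CC(=O)OC)ccc1OCc1ccccc1)O[C@H](c1ccc(OCc3ccccc3)cc1)CC2=O.[K+] | intermediate (not isolated)
23 | (2S)-5,7-bis(benzyloxy)-2-{4-(benzyloxy)-3-[(2S)-5-(benzyloxy)-2-[4-(benzyloxy)phenyl]-7-methoxy-4-oxochroman-8-yl]phenyl}chroman-4-one | COc1cc(OCc2ccccc2)c2c(c1-c1cc([C@@H]3CC(=O)c4c(OCc5ccccc5)cc(OCc5ccccc5)cc4O3)ccc1OCc1ccccc1)O[C@H](c1ccc(OCc3ccccc3)cc1)CC2=O | intermediate (product of the key step)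
24 | (2S)-5,7-dihydroxy-2-{4-hydroxy-3-[(2S)-5-hydroxy-2-(4-hydroxyphenyl)-7-methoxy-4-oxochroman-8-yl]phenyl}chroman-4-one | COc1cc(O)c2c(c1-c1cc([C@@H]3CC(=O)c4c(O)cc(O)cc4O3)ccc1O)O[C@H](c1ccc(O)cc1)CC2=O | target

Total step count: 13. Longest linear sequence: 9 steps (1, 2, 3, 6, 7, 8, 9, 12, 13).

Steps most likely to fail

Step 12 (new method). The aryl anion may be protonated before it reaches the ester, leaving an open aryl ether. The alkoxide may also undergo retro-aldol cleavage or β-elimination to a cinnamate, and adventitious base may open either flavanone ring by E1cB and erode a C2 centre. The fallback makes the same two bonds one at a time by known reactions; it sets out from 13 (with 19) and comes back at 23. The free alcohol 13 is O-arylated by the aryne from 19 (CsF, MeCN/toluene, rt), an O–H insertion that leaves the C–O bond at the stereocentre alone and should give methyl (3S)-3-Ar*-3-[3,5-bis(benzyloxy)phenoxy]propanoate F1. The ester is cleaved under neutral conditions (Me3SnOH, ClCH2CH2Cl, 70 °C) to (3S)-3-Ar*-3-[3,5-bis(benzyloxy)phenoxy]propanoic acid F2. Treatment with (CF3CO)2O in CH2Cl2 at 0 °C forms the mixed anhydride, which should acylate either of the two equivalent positions ortho to the ether oxygen (intramolecular Friedel–Crafts acylation) and deliver 23.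

Step 7. Aryl insertion into the electron-rich, peri-substituted chromone may be slow, aryl transfer to the aldehyde may compete, and ring opening of the product in the aqueous medium may erode the enantiomeric purity. The fallback forms the O1''–C2'' bond instead and resolves; it sets out from 3 and comes back at 11. Claisen–Schmidt condensation of 3 with 4-(benzyloxy)benzaldehyde (KOH, EtOH, rt) should give (2E)-1-[6-(benzyloxy)-2-hydroxy-3-iodo-4-methoxyphenyl]-3-[4-(benzyloxy)phenyl]prop-2-en-1-one F3. NaOAc in refluxing EtOH closes it by oxa-Michael addition to racemic 5-(benzyloxy)-2-[4-(benzyloxy)phenyl]-8-iodo-7-methoxychroman-4-one F4. Suzuki coupling of F4 with 8 (Pd(OAc)2, SPhos, K3PO4, toluene/H2O, 70 °C; any chalcone formed is recyclised with NaOAc) gives racemic 4-(benzyloxy)-3-{5-(benzyloxy)-2-[4-(benzyloxy)phenyl]-7-methoxy-4-oxochroman-8-yl}benzaldehyde F5. Preparative HPLC on a cellulose tris(3,5-dimethylphenylcarbamate) phase then delivers the (2S) enantiomer, 11.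

Step 8. The chromanone carbonyl may sequester the silicon Lewis acid and stall the reaction, or facial selectivity on this large aldehyde may be poor. The fallback replaces catalyst control by a covalently bound auxiliary with separable diastereomers; it sets out from 11 and comes back at 13. The tin enolate of 3-acetyl-4-isopropyl-1,3-thiazolidine-2-thione of the required handedness (Sn(OTf)2, N-ethylpiperidine, CH2Cl2, −40 °C) is treated with 11 at −78 °C (Nagao acetate aldol) to give (3S)-3-Ar*-3-hydroxy-1-(4-isopropyl-2-thioxo-1,3-thiazolidin-3-yl)propan-1-one F6, which is freed from its minor diastereomer by chromatography. Methanolysis (MeOH, imidazole, rt) then displaces the auxiliary and gives 13.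

Further compounds

F1 | step 12 | methyl (3S)-3-Ar*-3-[3,5-bis(benzyloxy)phenoxy]propanoate | COc1cc(OCc2ccccc2)c2c(c1-c1cc([C@@H](Oc3cc(OCc4ccccc4)cc(OCc4ccccc4)c3)CC(=O)OC)ccc1OCc1ccccc1)O[C@H](c1ccc(OCc3ccccc3)cc1)CC2=O
F2 | step 12 | (3S)-3-Ar*-3-[3,5-bis(benzyloxy)phenoxy]propanoic acid | COc1cc(OCc2ccccc2)c2c(c1-c1cc([C@@H](Oc3cc(OCc4ccccc4)cc(OCc4ccccc4)c3)CC(=O)O)ccc1OCc1ccccc1)O[C@H](c1ccc(OCc3ccccc3)cc1)CC2=O
F3 | step 7 | (2E)-1-[6-(benzyloxy)-2-hydroxy-3-iodo-4-methoxyphenyl]-3-[4-(benzyloxy)phenyl]prop-2-en-1-one | O=C(/C=C/c1ccc(OCc2ccccc2)cc1)c1c(O)c(I)c(OC)cc1OCc1ccccc1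
F4 | step 7 | racemic 5-(benzyloxy)-2-[4-(benzyloxy)phenyl]-8-iodo-7-methoxychroman-4-one | COc1cc(OCc2ccccc2)c2c(c1I)OC(c1ccc(OCc3ccccc3)cc1)CC2=O
F5 | step 7 | racemic 4-(benzyloxy)-3-{5-(benzyloxy)-2-[4-(benzyloxy)phenyl]-7-methoxy-4-oxochroman-8-yl}benzaldehyde | COc1cc(OCc2ccccc2)c2c(c1-c1cc(C=O)ccc1OCc1ccccc1)OC(c1ccc(OCc3ccccc3)cc1)CC2=O
F6 | step 8 | (3S)-3-Ar*-3-hydroxy-1-(4-isopropyl-2-thioxo-1,3-thiazolidin-3-yl)propan-1-one (auxiliary stereochemistry not shown) | COc1cc(OCc2ccccc2)c2c(c1-c1cc([C@@H](O)CC(=O)N3C(C(C)C)CSC3=S)ccc1OCc1ccccc1)O[C@H](c1ccc(OCc3ccccc3)cc1)CC2=O
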